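Counting D is the easy step: take it that an E that becomes L uses one D, and an E carried on to a bis adduct uses two. Two settings of elm, the flask asked about, are turned here, the D charge and the time.

| flask | E | D | remark | time |
|---|---|---|---|---|
| elm | 15 mM | 30 mM | the very flask that is asked about, followed so far |  |
| cedar | 30 mM | 30 mM | run made earlier |  |
| flask | 15 mM | 30.0 mM |  | 12 h |

| elm: time / h | elm: L / % | cedar: time / h | cedar: L / % |
|---|---|---|---|
| 0.417 | 11.8 | 2.50 | 21.7 |
| 0.667 | 13.9 | 5.00 | 20.5 |
| 1.33 | 20.4 | 8.00 | 20.9 |
| 2.50 | 21.7 | 10.0 | 21.7 |
| 5.00 | 19.8 | 12.0 | 19.4 |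

(scatter of a reading: 1 percentage point)

* equivalents of D to E, everything else as given, that leave most L at 12 h
* the amount of L then, in percent of the E charged
* the amount of L with the amounts as given

With e the share of E left and s the rate constant of L + D over that of E + D, the two steps give [L] = (e − e^s)/(s − 1) of the E charged, whatever path [D] takes.

Cedar's readings average 20.8%, with a scatter of 1 percentage point on each. If this plateau marks the end of cedar's 30 mM of D, the count gives e = 39.6%. At that e, a trial s of 2 gives 23.9% and a trial s of 3 gives 16.7%. Interpolating in logarithms, my reckoning reads the selectivity factor, s = 2.38.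

Turning D first: the curve peaks at e = 53.4% with L at 22.4%, and the count puts that peak at 0.709 equivalents of D. Elm's highest reading, 21.7% at 2.50 h, lies near that L.

Turning time: cedar's readings run from 21.7% at 2.50 h to 19.4% at 12.0 h. Elm carries twice as much D as E, so the count gives [D] = 2[E] + [L], and as a rough step my reckoning lets 1/[E] climb linearly with time. Placing the curve's peak at the time of that reading, elm at 12 h comes to e = 19.3% and L = 12.5%.

The forecast, which calls “best case is D exhausted right at the L maximum”, gives 0.77 equiv, more than my charge, with 22.5% there, and 11% as given, less than my L.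

The flask gives 11.6% of L as charged, and 22.0% at 0.868 equiv.

    L ⇌ Z (K = 0.230, k = 2.52 × 10⁻⁴ s⁻¹)
    E + D → L + X (k = 0.00351 M⁻¹ s⁻¹)
    D + L → J + X (k = 0.00750 M⁻¹ s⁻¹)
    G ⇌ X, rate k4*(cs4 - [X]) while solid is left; crystals form when [X] > cs4 (solubility = 6.20 mM, k = 0.00478 s⁻¹)

At 12 h the flask holds Z at 2.71% beside L. The curve with s = 2.38, fed the 13.7% of E then present, gives 9.28%, which falls short of the flask by 2.3 points. With 7.5 mM of D, E stands at 65.3% at the same time, the curve gives 21.0%, and that flask holds 19.4% of L.

The earlier runs and the new flask were computed from invented constants; the scatter is artificial.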